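Don't hunt the target's peak along the clock. Divide the target's net rate by the starting material's rate, and time drops out.

the same everywhere: free catalyst 1 mol%

| charge | starting material | remark | time |
|---|---|---|---|
| elm | 0.40 M | run made earlier |  |
| flask | 0.80 M |  | 40 h |
1. time, not beyond 40 h, at which the flask holds most target
2. the amount of target, in percent of the starting material charged, at that time
- no earlier run changes the charge of free catalyst; that part of a forecast is a guess
elm run (percent of the starting material charged)

| time / h | target / % | starting material / % |
|---|---|---|
| 0.667 | 7.6 | 84.6 |
| 2.00 | 7.6 | 62.4 |
| 4.00 | 5.6 | 38.2 |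
| 6.00 | 2.5 | 22.6 |
| 8.00 | 1.3 | 12.7 |

(each reading ± 0.5 percentage points)

Let a and p be starting material and target as fractions of the charge. Assume that making and losing target both run through free catalyst, first order in it, so the catalyst cancels from dp/da as well. What remains is the selectivity factor σ, the rate constant for losing target over that for making it. On this assumption, late in a run, p/a tends to the reciprocal of σ less one.

Read the rows. The ratio p/a is 0.147 at 4.00 h, 0.111 at 6.00 h and 0.102 at 8.00 h, which is noisy, so pool these rows: 0.128. That gives, as a reading with the scatter of these rows, σ, the target's loss constant over its making constant, 8.82.

The peak stands where p/a equals the reciprocal of σ, which integration puts at a = 75.7%, with p = 8.58%. On this assumption the charge does not enter, so I expect that height in the flask. The elm run's row at 2.00 h gives a decay constant of 0.236 h⁻¹, so I put the elm run at that a near 1.18 h. The flask holds twice the catalyst concentration of the elm run, so my reckoning for the flask's peak time is 0.590 h.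

The forecast gives a best time of 1.7 h (1.1 h to 2.8 h) and a height of 8.6% (6.5% to 11.5%): “If saturation slows both steps alike, the peak height stays about the same at double concentration, but it comes later”. We part on the time.

The flask holds most target at 0.681 h, with 8.79%.

    starting material + free catalyst ⇌ catalyst intermediate A (K = 3.10 M⁻¹, k = 0.0190 M⁻¹ s⁻¹)
    catalyst intermediate A → catalyst intermediate B (k = 0.370 s⁻¹)
    catalyst intermediate B → free catalyst + target (k = 0.0530 s⁻¹)
    free catalyst + target → free catalyst + over-reaction product (k = 0.160 M⁻¹ s⁻¹)

At that moment the flask holds 75.1% starting material against 8.79% target, a ratio a/p of 8.54, where the elm readings gave σ as 8.82. Carry σ to the neighbour flask with 2.5 mol% of free catalyst: it puts the target's peak at 8.58%, and that flask reaches 8.78%.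

Readings and results come from a simulation for an exercise; the scatter is artificial.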